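**Plan**

- Numbering: ring A is the arene (C4a, C5–C8, C8a); ring B holds C1 (side chain C1′–C5′), C2, C3 and C4 (methyl); OH on C5 and C6, CO2H on C7.
- Retrosynthetic cuts, in order: C7–CO2H; C2–C3 of ring B; C1–C1′; C8a–C1; C3–C4; C3′–C4′. The C2–C3 cut is possible because C2 and C3 are bare CH2 groups between the two benzylic stereocentres C1 and C4, so each can be the inner carbon of a vinyl group and the bond can be made by olefin metathesis.
- Forward: ring A is bought as 2,3-dihydroxybenzaldehyde. The C4 arm is made on the simple styrene, bromine is placed at C8a, and the C1 arm is added as an aryl vinyl carbinol that is allylated by the finished side-chain aldehyde. Ring B then closes by metathesis, followed by saturation, C7 carboxylation and global deprotection.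
- Stereochemistry: C4 from nickel/phosphoramidite hydrovinylation; C1 and C1′ together from iridium/phosphoramidite plus prolinol silyl ether dual catalysis; C5′ from (R)-3-bromo-2-methylpropan-1-ol.
- Protecting groups: MOM on both phenols (directs lithiation to C7), TBS on both primary alcohols; all four leave in one acid step.

Key step: step 12

Assumption: the antipodes of the chiral ligands and of the amine named in steps 3 and 10 are those expected from the accepted induction models for these catalyst families; each is available in both mirror-image forms, so a reversed sense would only mean using the other antipode.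

**Route**

Step 1
Reactants: 1 2,3-dihydroxybenzaldehyde
Product: 2 2,3-bis(methoxymethoxy)benzaldehyde
Conditions: MOMCl, i-Pr2NEt, CH2Cl2, 0 °C → rt
Reagents that add atoms: chloromethyl methyl ether, COCCl
Why: Double O-alkylation of the phenols (MOM protection) should give acetals that tolerate ylide, organolithium, nickel, iridium and ruthenium chemistry, later direct lithiation to C7 and leave under aqueous acid.

Step 2
Reactants: 2 2,3-bis(methoxymethoxy)benzaldehyde
Product: 3 1-ethenyl-2,3-bis(methoxymethoxy)benzene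
Conditions: Ph3PCH3Br, KOtBu, THF, 0 °C → rt
Reagents that add atoms: methyltriphenylphosphonium bromide, C[P+](c1ccccc1)(c1ccccc1)c1ccccc1.[Br-]
Why: Wittig methylenation of a non-enolisable aryl aldehyde should give the styrene needed for hydrovinylation.

Step 3
Reactants: 3 1-ethenyl-2,3-bis(methoxymethoxy)benzene
Product: 4 1-[(2R)-but-3-en-2-yl]-2,3-bis(methoxymethoxy)benzene
Conditions: C2H4 (1 atm), [Ni(C3H5)Br]2 (1 mol%), (Sa,Rc,Rc)-BINOL phosphoramidite of bis(1-phenylethyl)amine (2 mol%), Na[B(3,5-(CF3)2C6H3)4] (2.5 mol%), CH2Cl2, −70 °C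
Reagents that add atoms: ethene, C=C
Why: Asymmetric hydrovinylation, in which the cationic nickel hydride adds to the styrene to give an η3-benzyl complex, ethylene inserts at the benzylic carbon and β-hydride elimination releases the 3-arylbut-1-ene, with the phosphoramidite selecting the alkene face so that C4 forms as (R); the styrene has only one ortho alkoxy group, which is within the known scope, and at −70 °C the product alkene should not migrate.

Step 4
Reactants: 4 1-[(2R)-but-3-en-2-yl]-2,3-bis(methoxymethoxy)benzene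
Product: 5 1-bromo-2-[(2R)-but-3-en-2-yl]-3,4-bis(methoxymethoxy)benzene
Conditions: NBS (1.05 equiv), MeCN, 0 °C → rt, dark
Reagents that add atoms: N-bromosuccinimide, O=C1CCC(=O)N1Br
Why: Electrophilic aromatic bromination should go para to the C6 oxygen, the only alkoxy group free to conjugate because the C5 acetal is flanked on both sides and twisted out of plane, which puts bromine on C8a; the polar, radical-free medium should spare the monosubstituted alkene and the C4–H bond.

Step 5
Reactants: 5 1-bromo-2-[(2R)-but-3-en-2-yl]-3,4-bis(methoxymethoxy)benzene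
Product: 7 (1RS)-1-{2-[(2R)-but-3-en-2-yl]-3,4-bis(methoxymethoxy)phenyl}prop-2-en-1-ol, via aryllithium 6 (not isolated)
Conditions: n-BuLi, THF, −78 °C; acrolein, −78 °C; H2O
Reagents that add atoms: n-butyllithium, [Li]CCCC (lithium in 6 only); acrolein, C=CC=O
Why: Bromine–lithium exchange followed by 1,2-addition of the aryllithium to acrolein should give the branched allylic alcohol, whose carbinol configuration does not matter because step 10 ionises it.

Step 6
Reactants: 8 (2R)-3-bromo-2-methylpropan-1-ol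
Product: 9 [(2R)-3-bromo-2-methylpropoxy](tert-butyl)dimethylsilane
Conditions: TBSCl, imidazole, CH2Cl2, rt
Reagents that add atoms: tert-butyldimethylsilyl chloride, CC(C)(C)[Si](C)(C)Cl
Why: Silylation of the primary alcohol masks the C5′ hydroxymethyl group without involving the stereocentre.

Step 7
Reactants: 9 [(2R)-3-bromo-2-methylpropoxy](tert-butyl)dimethylsilane
Product: 10 tert-butyl(dimethyl){[(2S)-2-methylhept-6-en-1-yl]oxy}silane
Conditions: CH2=CHCH2CH2MgBr, Li2CuCl4 (3 mol%), THF, −20 °C → rt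
Reagents that add atoms: but-3-en-1-ylmagnesium bromide, C=CCC[Mg]Br
Why: Copper-catalysed sp3–sp3 coupling of a primary alkyl bromide with a Grignard reagent (Kochi coupling) should join C3′ to C4′ one carbon away from the untouched C5′ stereocentre.

Step 8
Reactants: 10 tert-butyl(dimethyl){[(2S)-2-methylhept-6-en-1-yl]oxy}silane
Product: 12 (6S)-7-{[tert-butyl(dimethyl)silyl]oxy}-6-methylheptan-1-ol, via B-alkyl-9-borabicyclononane 11 (not isolated)
Conditions: 9-BBN, THF, 0 °C → rt; NaOH, H2O2, 0 °C → rt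
Reagents that add atoms: 9-borabicyclo[3.3.1]nonane, B1C2CCCC1CCC2 (boron in 11 only); hydrogen peroxide, OO
Why: Anti-Markovnikov hydroboration of the terminal alkene and oxidative work-up should place the hydroxyl on the terminal carbon.

Step 9
Reactants: 12 (6S)-7-{[tert-butyl(dimethyl)silyl]oxy}-6-methylheptan-1-ol
Product: 13 (6S)-7-{[tert-butyl(dimethyl)silyl]oxy}-6-methylheptanal
Conditions: TEMPO (10 mol%), PhI(OAc)2, CH2Cl2, rt
Reagents that add atoms: none
Why: TEMPO-catalysed oxidation with PhI(OAc)2 should stop at the aldehyde and is mild enough for the TBS ether; the α-carbon is a CH2 group, so nothing can epimerise.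

Step 10
Reactants: 7 (1RS)-1-{2-[(2R)-but-3-en-2-yl]-3,4-bis(methoxymethoxy)phenyl}prop-2-en-1-ol; 13 (6S)-7-{[tert-butyl(dimethyl)silyl]oxy}-6-methylheptanal
Product: 15 (2S,3S)-3-{2-[(2R)-but-3-en-2-yl]-3,4-bis(methoxymethoxy)phenyl}-2-[(4S)-5-{[tert-butyl(dimethyl)silyl]oxy}-4-methylpentyl]pent-4-en-1-ol, via pent-4-enal 14 (not isolated)
Conditions: [Ir(cod)Cl]2 (3 mol%), (R)-BINOL phosphoramidite of 5H-dibenzo[b,f]azepine (12 mol%), (R)-2-{bis[3,5-bis(trifluoromethyl)phenyl](trimethylsilyloxy)methyl}pyrrolidine (15 mol%), (MeO)2P(O)OH (promoter), ClCH2CH2Cl, 25 °C; then MeOH, NaBH4, 0 °C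
Reagents that add atoms: none
Why: Dual iridium/enamine catalysis (α-allylation of a linear aldehyde with a branched aryl allylic alcohol), in which either carbinol epimer of 7 is ionised to an η3-allyl iridium complex whose open face is fixed by the phosphoramidite–olefin ligand and the E-enamine of 13 attacks the benzylic terminus from the face left free by the diarylsilyloxymethyl group, so that C1 (S) is set by the ligand and C1′ (S) by the amine independently; NaBH4 then reduces aldehyde 14 in the same flask before its α-centre can epimerise.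

Step 11
Reactants: 15 (2S,3S)-3-{2-[(2R)-but-3-en-2-yl]-3,4-bis(methoxymethoxy)phenyl}-2-[(4S)-5-{[tert-butyl(dimethyl)silyl]oxy}-4-methylpentyl]pent-4-en-1-ol
Product: 16 (2S,3S)-3-{2-[(2R)-but-3-en-2-yl]-3,4-bis(methoxymethoxy)phenyl}-1-{[tert-butyl(dimethyl)silyl]oxy}-2-[(4S)-5-{[tert-butyl(dimethyl)silyl]oxy}-4-methylpentyl]pent-4-ene
Conditions: TBSCl, imidazole, DMF, rt
Reagents that add atoms: tert-butyldimethylsilyl chloride, CC(C)(C)[Si](C)(C)Cl
Why: Silylation of the new primary alcohol gives the fully protected diene for metathesis.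

Step 12
Reactants: 16 (2S,3S)-3-{2-[(2R)-but-3-en-2-yl]-3,4-bis(methoxymethoxy)phenyl}-1-{[tert-butyl(dimethyl)silyl]oxy}-2-[(4S)-5-{[tert-butyl(dimethyl)silyl]oxy}-4-methylpentyl]pent-4-ene
Product: 17 (1S,4R)-1-[(2S,6S)-1,7-bis{[tert-butyl(dimethyl)silyl]oxy}-6-methylheptan-2-yl]-5,6-bis(methoxymethoxy)-4-methyl-1,4-dihydronaphthalene
Conditions: second-generation Grubbs catalyst (H2IMes)(PCy3)Cl2Ru=CHPh (5 mol%), 1,4-benzoquinone (10 mol%), CH2Cl2 (0.005 M), 40 °C; ethyl vinyl ether quench
Reagents that add atoms: none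
Why: Ring-closing olefin metathesis: the ruthenium benzylidene exchanges with one terminal vinyl group, the new alkylidene undergoes [2+2] cycloaddition with the second vinyl group, and cycloreversion of the ruthenacyclobutane expels ethylene and forms C2=C3. The closest known reaction type is the ring-closing metathesis of 1,2-bis(allyl)benzenes to 1,4-dihydronaphthalenes. Ring B closes as a six-membered carbocycle at the C2–C3 bond, the two vinyl groups being held side by side because C1 and C4 sit on the adjacent ring A carbons C8a and C4a. No stereocentre is formed: C4, C1/C1′ and C5′ were fixed in steps 3, 10 and 6–7 and are not touched, so the 1,4-trans relationship is not a ring-closure problem. The step needs only chemoselectivity, namely cyclisation over oligomerisation and no ruthenium hydride migration of the new double bond into conjugation with ring A (which would erase C1 or C4); ortho pre-organisation and high dilution should secure the first, and benzoquinone, a short reaction time and the vinyl ether quench the second.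

Step 13
Reactants: 17 (1S,4R)-1-[(2S,6S)-1,7-bis{[tert-butyl(dimethyl)silyl]oxy}-6-methylheptan-2-yl]-5,6-bis(methoxymethoxy)-4-methyl-1,4-dihydronaphthalene
Product: 18 (1S,4R)-1-[(2S,6S)-1,7-bis{[tert-butyl(dimethyl)silyl]oxy}-6-methylheptan-2-yl]-5,6-bis(methoxymethoxy)-4-methyl-1,2,3,4-tetrahydronaphthalene
Conditions: H2 (4 atm), RhCl(PPh3)3 (10 mol%), PhMe–EtOH, 25 °C
Reagents that add atoms: none
Why: Homogeneous hydrogenation with RhCl(PPh3)3 should saturate the cis-disubstituted C2=C3 bond without the double-bond migration common with palladium on carbon, so the benzylic stereocentres C1 and C4 are kept and the arene, acetals and silyl ethers stay intact.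

Step 14
Reactants: 18 (1S,4R)-1-[(2S,6S)-1,7-bis{[tert-butyl(dimethyl)silyl]oxy}-6-methylheptan-2-yl]-5,6-bis(methoxymethoxy)-4-methyl-1,2,3,4-tetrahydronaphthalene
Product: 20 (5R,8S)-8-[(2S,6S)-1,7-bis{[tert-butyl(dimethyl)silyl]oxy}-6-methylheptan-2-yl]-3,4-bis(methoxymethoxy)-5-methyl-5,6,7,8-tetrahydronaphthalene-2-carboxylic acid, via C7 aryllithium 19 (not isolated)
Conditions: n-BuLi, TMEDA, THF, −78 → 0 °C; CO2, −78 °C → rt; 1 M HCl to pH 4, 0 °C
Reagents that add atoms: n-butyllithium, [Li]CCCC (lithium in 19 only); carbon dioxide, O=C=O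
Why: Directed ortho-metalation, in which C7–H is the only ring hydrogen ortho to an alkoxy directing group (the C6 MOM acetal), so lithiation and trapping with CO2 should install the acid there while the silyl ethers and the tertiary benzylic C–H bonds are left alone.

Step 15
Reactants: 20 (5R,8S)-8-[(2S,6S)-1,7-bis{[tert-butyl(dimethyl)silyl]oxy}-6-methylheptan-2-yl]-3,4-bis(methoxymethoxy)-5-methyl-5,6,7,8-tetrahydronaphthalene-2-carboxylic acid
Product: 21 (5R,8S)-8-[(2S,6S)-1,7-dihydroxy-6-methylheptan-2-yl]-3,4-dihydroxy-5-methyl-5,6,7,8-tetrahydronaphthalene-2-carboxylic acid (CNP0255074.1)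
Conditions: 3 M aq. HCl–THF (1:2), 40 °C, argon
Reagents that add atoms: none
Why: Aqueous acid should hydrolyse both MOM acetals and both TBS ethers in one operation (global deprotection); none of the four stereocentres is acid-labile and the aqueous medium avoids esterification of the acid.

**Compound list**

1 | 2,3-dihydroxybenzaldehyde | O=Cc1cccc(O)c1O | starting material
2 | 2,3-bis(methoxymethoxy)benzaldehyde | O=Cc1cccc(OCOC)c1OCOC | intermediate
3 | 1-ethenyl-2,3-bis(methoxymethoxy)benzene | C=Cc1cccc(OCOC)c1OCOC | intermediate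
4 | 1-[(2R)-but-3-en-2-yl]-2,3-bis(methoxymethoxy)benzene | C=C[C@@H](C)c1cccc(OCOC)c1OCOC | intermediate
5 | 1-bromo-2-[(2R)-but-3-en-2-yl]-3,4-bis(methoxymethoxy)benzene | C=C[C@@H](C)c1c(Br)ccc(OCOC)c1OCOC | intermediate
6 | {2-[(2R)-but-3-en-2-yl]-3,4-bis(methoxymethoxy)phenyl}lithium | C=C[C@@H](C)c1c([Li])ccc(OCOC)c1OCOC | intermediate
7 | (1RS)-1-{2-[(2R)-but-3-en-2-yl]-3,4-bis(methoxymethoxy)phenyl}prop-2-en-1-ol | C=C[C@@H](C)c1c(C(O)C=C)ccc(OCOC)c1OCOC | intermediate
8 | (2R)-3-bromo-2-methylpropan-1-ol | C[C@H](CO)CBr | starting material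
9 | [(2R)-3-bromo-2-methylpropoxy](tert-butyl)dimethylsilane | C[C@H](CO[Si](C)(C)C(C)(C)C)CBr | intermediate
10 | tert-butyl(dimethyl){[(2S)-2-methylhept-6-en-1-yl]oxy}silane | C[C@H](CO[Si](C)(C)C(C)(C)C)CCCC=C | intermediate
11 | 9-[(6S)-7-{[tert-butyl(dimethyl)silyl]oxy}-6-methylheptyl]-9-borabicyclo[3.3.1]nonane | C[C@H](CO[Si](C)(C)C(C)(C)C)CCCCCB1C2CCCC1CCC2 | intermediate
12 | (6S)-7-{[tert-butyl(dimethyl)silyl]oxy}-6-methylheptan-1-ol | C[C@H](CO[Si](C)(C)C(C)(C)C)CCCCCO | intermediate
13 | (6S)-7-{[tert-butyl(dimethyl)silyl]oxy}-6-methylheptanal | C[C@H](CO[Si](C)(C)C(C)(C)C)CCCCC=O | intermediate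
14 | (2S,3S)-3-{2-[(2R)-but-3-en-2-yl]-3,4-bis(methoxymethoxy)phenyl}-2-[(4S)-5-{[tert-butyl(dimethyl)silyl]oxy}-4-methylpentyl]pent-4-enal | C=C[C@@H](C)c1c(OCOC)c(OCOC)ccc1[C@@H](C=C)[C@@H](C=O)CCC[C@H](C)CO[Si](C)(C)C(C)(C)C | intermediate
15 | (2S,3S)-3-{2-[(2R)-but-3-en-2-yl]-3,4-bis(methoxymethoxy)phenyl}-2-[(4S)-5-{[tert-butyl(dimethyl)silyl]oxy}-4-methylpentyl]pent-4-en-1-ol | C=C[C@@H](C)c1c(OCOC)c(OCOC)ccc1[C@@H](C=C)[C@@H](CO)CCC[C@H](C)CO[Si](C)(C)C(C)(C)C | intermediate
16 | (2S,3S)-3-{2-[(2R)-but-3-en-2-yl]-3,4-bis(methoxymethoxy)phenyl}-1-{[tert-butyl(dimethyl)silyl]oxy}-2-[(4S)-5-{[tert-butyl(dimethyl)silyl]oxy}-4-methylpentyl]pent-4-ene | C=C[C@@H](C)c1c(OCOC)c(OCOC)ccc1[C@@H](C=C)[C@@H](CO[Si](C)(C)C(C)(C)C)CCC[C@H](C)CO[Si](C)(C)C(C)(C)C | intermediate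
17 | (1S,4R)-1-[(2S,6S)-1,7-bis{[tert-butyl(dimethyl)silyl]oxy}-6-methylheptan-2-yl]-5,6-bis(methoxymethoxy)-4-methyl-1,4-dihydronaphthalene | C[C@H](CO[Si](C)(C)C(C)(C)C)CCC[C@H](CO[Si](C)(C)C(C)(C)C)[C@@H]1C=C[C@@H](C)c2c1ccc(OCOC)c2OCOC | intermediate
18 | (1S,4R)-1-[(2S,6S)-1,7-bis{[tert-butyl(dimethyl)silyl]oxy}-6-methylheptan-2-yl]-5,6-bis(methoxymethoxy)-4-methyl-1,2,3,4-tetrahydronaphthalene | C[C@H](CO[Si](C)(C)C(C)(C)C)CCC[C@H](CO[Si](C)(C)C(C)(C)C)[C@@H]1CC[C@@H](C)c2c1ccc(OCOC)c2OCOC | intermediate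
19 | {(5R,8S)-8-[(2S,6S)-1,7-bis{[tert-butyl(dimethyl)silyl]oxy}-6-methylheptan-2-yl]-3,4-bis(methoxymethoxy)-5-methyl-5,6,7,8-tetrahydronaphthalen-2-yl}lithium | C[C@H](CO[Si](C)(C)C(C)(C)C)CCC[C@H](CO[Si](C)(C)C(C)(C)C)[C@@H]1CC[C@@H](C)c2c1cc([Li])c(OCOC)c2OCOC | intermediate
20 | (5R,8S)-8-[(2S,6S)-1,7-bis{[tert-butyl(dimethyl)silyl]oxy}-6-methylheptan-2-yl]-3,4-bis(methoxymethoxy)-5-methyl-5,6,7,8-tetrahydronaphthalene-2-carboxylic acid | C[C@H](CO[Si](C)(C)C(C)(C)C)CCC[C@H](CO[Si](C)(C)C(C)(C)C)[C@@H]1CC[C@@H](C)c2c1cc(C(=O)O)c(OCOC)c2OCOC | intermediate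
21 | (5R,8S)-8-[(2S,6S)-1,7-dihydroxy-6-methylheptan-2-yl]-3,4-dihydroxy-5-methyl-5,6,7,8-tetrahydronaphthalene-2-carboxylic acid | C[C@H](CO)CCC[C@H](CO)[C@@H]1CC[C@@H](C)c2c1cc(C(=O)O)c(O)c2O | target

**Step count**

Total: 15 steps. Longest linear sequence: 11 steps (steps 1–5 and 10–15); the side-chain aldehyde 13 takes 4 steps (6–9).

**Steps most likely to fail**

Step 10. The allyl–iridium terminus is crowded by the ortho sec-alkyl arm, so ionisation or enamine attack may be slow. The α-centre of aldehyde 14 may epimerise before reduction, and the acidic promoter may strip MOM or TBS groups. The fallback replaces the dual catalysis by an enantioselective ester-enolate Claisen rearrangement; it sets out from 7 (and uses 13) and returns at 15. A 1,3-transposition of the hydroxyl group of 7 (Ph3SiOReO3 cat., Et2O, 0 °C) should give (2E)-3-{2-[(2R)-but-3-en-2-yl]-3,4-bis(methoxymethoxy)phenyl}prop-2-en-1-ol F1. Aldehyde 13 is oxidised (NaClO2, NaH2PO4, 2-methylbut-2-ene) to (6S)-7-{[tert-butyl(dimethyl)silyl]oxy}-6-methylheptanoic acid F2. DCC/DMAP esterification of the two should give the (E)-3-arylprop-2-enyl (6S)-7-silyloxy-6-methylheptanoate F3. The boron enolate of F3 is formed with a chiral 2-bromo-4,5-diphenyl-1,3-bis(arylsulfonyl)-1,3,2-diazaborolidine and a tertiary amine; the antipode and the amine/solvent pair are chosen for the 2,3-anti series. It should rearrange through a chair transition state to (2S,3S)-3-{2-[(2R)-but-3-en-2-yl]-3,4-bis(methoxymethoxy)phenyl}-2-[(4S)-5-{[tert-butyl(dimethyl)silyl]oxy}-4-methylpentyl]pent-4-enoic acid F4. LiAlH4 reduction then gives 15.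

Step 4. Bromine may enter at C7 or C8 instead of C8a, add to the vinyl group, or substitute the doubly activated C4–H bond by a radical path. The fallback brominates before any alkene is present; it sets out from 2 and returns at 5. NBS in DMF should brominate aldehyde 2 para to the same oxygen to give 6-bromo-2,3-bis(methoxymethoxy)benzaldehyde F5. Wittig methylenation as in step 2 gives 1-bromo-2-ethenyl-3,4-bis(methoxymethoxy)benzene F6. The nickel hydrovinylation of step 3 applied to F6 gives 5 directly, at the price of a styrene flanked on both sides.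

Step 3. Chelation of the cationic nickel by the ortho MOM acetal may erode the enantio-induction, and the product may isomerise to the conjugated 2-arylbut-2-ene or oligomerise. The fallback sets C4 by copper-catalysed asymmetric allylic methylation; it sets out from 2 and returns at 4. Horner–Wadsworth–Emmons reaction with triethyl phosphonoacetate/NaH should give ethyl (2E)-3-[2,3-bis(methoxymethoxy)phenyl]prop-2-enoate F7. DIBAL-H reduction gives (2E)-3-[2,3-bis(methoxymethoxy)phenyl]prop-2-en-1-ol F8. CBr4/PPh3 gives 1-[(1E)-3-bromoprop-1-en-1-yl]-2,3-bis(methoxymethoxy)benzene F9. MeMgBr with catalytic CuBr·SMe2 and the Taniaphos antipode chosen for (R), in CH2Cl2 at −75 °C, should displace bromide in the SN2′ sense to give 4.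

**Further compounds**

F1 | step 10 | (2E)-3-{2-[(2R)-but-3-en-2-yl]-3,4-bis(methoxymethoxy)phenyl}prop-2-en-1-ol | C=C[C@@H](C)c1c(/C=C/CO)ccc(OCOC)c1OCOC
F2 | step 10 | (6S)-7-{[tert-butyl(dimethyl)silyl]oxy}-6-methylheptanoic acid | C[C@H](CO[Si](C)(C)C(C)(C)C)CCCCC(=O)O
F3 | step 10 | (2E)-3-{2-[(2R)-but-3-en-2-yl]-3,4-bis(methoxymethoxy)phenyl}prop-2-en-1-yl (6S)-7-{[tert-butyl(dimethyl)silyl]oxy}-6-methylheptanoate | C=C[C@@H](C)c1c(/C=C/COC(=O)CCCC[C@H](C)CO[Si](C)(C)C(C)(C)C)ccc(OCOC)c1OCOC
F4 | step 10 | (2S,3S)-3-{2-[(2R)-but-3-en-2-yl]-3,4-bis(methoxymethoxy)phenyl}-2-[(4S)-5-{[tert-butyl(dimethyl)silyl]oxy}-4-methylpentyl]pent-4-enoic acid | C=C[C@@H](C)c1c(OCOC)c(OCOC)ccc1[C@@H](C=C)[C@@H](C(=O)O)CCC[C@H](C)CO[Si](C)(C)C(C)(C)C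
F5 | step 4 | 6-bromo-2,3-bis(methoxymethoxy)benzaldehyde | O=Cc1c(Br)ccc(OCOC)c1OCOC
F6 | step 4 | 1-bromo-2-ethenyl-3,4-bis(methoxymethoxy)benzene | C=Cc1c(Br)ccc(OCOC)c1OCOC
F7 | step 3 | ethyl (2E)-3-[2,3-bis(methoxymethoxy)phenyl]prop-2-enoate | CCOC(=O)/C=C/c1cccc(OCOC)c1OCOC
F8 | step 3 | (2E)-3-[2,3-bis(methoxymethoxy)phenyl]prop-2-en-1-ol | OC/C=C/c1cccc(OCOC)c1OCOC
F9 | step 3 | 1-[(1E)-3-bromoprop-1-en-1-yl]-2,3-bis(methoxymethoxy)benzene | BrC/C=C/c1cccc(OCOC)c1OCOC
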